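The numbers in the tables were generated by integration with made-up constants, noise included.

- A small charge of substrate, 0.200 M, meets 1.30 M of reagent in the south-west run. I follow one substrate molecule there: either reagent captures it and it becomes target, or it leaks into something else.

| flask | substrate | reagent | time |
|---|---|---|---|
| north | 0.600 M | 0.660 M |  |
| east | 0.360 M | 0.420 M |  |
| north-west | 0.300 M | 0.660 M |  |
| south | 0.600 M | 0.330 M |  |
| south-west | 0.200 M | 1.30 M | 9.8 h |

| run | time / h | [target] / M |
|---|---|---|
| north run | 1.4 | 0.1119 |
| north run | 2.8 | 0.1780 |
| north run | 4.2 | 0.2153 |
| north run | 5.6 | 0.2426 |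
| north run | 7.0 | 0.2615 |
| north run | 8.4 | 0.2724 |
| north run | 9.8 | 0.2801 |
| east run | 1.4 | 0.0490 |
| east run | 2.8 | 0.0795 |
| east run | 4.2 | 0.1059 |
| east run | 5.6 | 0.1204 |
| east run | 7.0 | 0.1262 |
| east run | 8.4 | 0.1391 |
| east run | 9.8 | 0.1453 |
| north-west run | 1.4 | 0.0581 |
| north-west run | 2.8 | 0.1052 |
| north-west run | 4.2 | 0.1287 |
| north-west run | 5.6 | 0.1483 |
| north-west run | 7.0 | 0.1570 |
| north-west run | 8.4 | 0.1694 |
| north-west run | 9.8 | 0.1746 |
| south run | 1.4 | 0.0588 |
| south run | 2.8 | 0.0947 |
| south run | 4.2 | 0.1227 |
| south run | 5.6 | 0.1348 |
| south run | 7.0 | 0.1473 |
| south run | 8.4 | 0.1559 |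
| south run | 9.8 | 0.1614 |

(standard deviation of a reading: 0.002 M)

- order of the initial rate in [reagent], near the charge of the north run, the rate being that where two percent of its substrate are target
- order of the initial rate in [substrate], near the charge of the north run, the rate being that where two percent of its substrate are target (one fixed amount of target, the same in the runs compared)
- target in the south-west run at 9.8 h, as a share of the substrate charged

- Overall: substrate + reagent -> target.
- Constant volume, constant temperature.
- "The second partner" is reagent.
- An order is taken over about fifteen percent of the charge, up and down.

- Halving the substrate takes the first reading from 0.1119 M in the north run to 0.0581 M in the north-west run, and halving the reagent takes it to 0.0588 M in the south run. I therefore commit to orders of 0.946 in substrate and 0.928 in reagent, read across a wider span than the one asked.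
- The north readings already curve at 2.8 h, so I treat the first two as an exponential approach: x, the second reading over the first less one, is 0.591, which gives a starting rate in the north run of 0.103 M/h. That rate over the product of the north charges gives a rate constant k = 0.260 /M/h. The capture rate a is k times [reagent].
- First rung: in the south-west run reagent stands at 6.50 times the substrate, so a falls by at most 15.4 % (pseudo-first-order). Taking reagent as its charge less 0.5 of the substrate charge gives a = 0.312 /h, a capture time of 3.21 h.
- Next rung: in the north-west run, with reagent taken as 0.575 M, a = 0.149 /h, so capture takes 6.71 h, slower than in the south-west run.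
- Last rung: the north-west slope from 7.0 h to 9.8 h is 0.00629 M/h. Dividing by k and the north-west reagent at 8.4 h reads 0.0494 M of substrate still there in that run. Target 0.1694 M out of 0.251 M gone in the north-west run is a share of 67.6 %.
- That reading gives the leak rate λ, the chance per hour that a waiting substrate molecule ends as anything but target, λ = a × (share lost)/(share made) = 0.0716 /h. Its time of 14.0 h is the slowest rung, and longer than the 9.8 h window.
- At the south-west fork the share is a/(a+λ) = 81.3 %, and the fork is 97.7 % passed by 9.8 h, so I commit to 79.4 %.
- The forecast gives orders of 0.97 in reagent and 0.95 in substrate and a south-west yield of 88 %, higher than my yield, and opens: “The curves flatten far too early for simple second-order kinetics”.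
- The flask gives orders of 1.0 in reagent and 1.0 in substrate, and 78.4 % of the substrate charged as target in the south-west run at 9.8 h. A fit in which the product reacts on with the second partner leaves a root mean square residual of 6.1 times the scatter.

    substrate + reagent → target + by-product (0.2826 /M/h)
    target → decomposed product (0.01822 /h)
    2 substrate → homo dimer (0.1357 /M/h)

- In the east run, reagent taken as 0.347 M gives a = 0.0902 /h. With λ the east fork share is 55.7 %, so λ puts east target at 0.160 M by 9.8 h, higher than the east reading of 0.1453 M.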